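The route disconnects two bonds at once, C3–C1′ and C4–C4a. This leads back to a linear, enantiopure 1-aryloxy-3-arylpropan-2-yl mesylate assembled from (R)-glycidyl nosylate. On ionisation the B ring, whose O2′ and pyran O4′ lie ortho and para to C1′, should migrate from C4 to C3 through a phenonium ion with inversion. C4a of the A ring (para to O7, ortho to O1, with C8 blocked by prenyl) then opens the ion at CH2. One operation closes the dihydropyran ring, creates the isoflavan 1,2-diaryl connectivity and sets C3. No hydrogenation is needed, so the prenyl and chromene alkenes are not endangered.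

Key step: step 10

Remark: the SMILES is read as the (3R)-isoflavan. Isoflavan numbering (O1, C2–C4, C4a–C8a, B ring C1′–C6′) is also used for the acyclic precursors.

Step 1
Reactants: 1 resorcinol
Product: 2 1,3-bis(methoxymethoxy)benzene
Conditions: NaH, MOMCl, DMF, 0 °C → rt
Reagents that add atoms: chloromethyl methyl ether (MOMCl), COCCl
Why: Williamson-type O-alkylation of the bis-phenoxide installs the two acetal groups that direct the next metalation.

Step 2
Reactants: 2 1,3-bis(methoxymethoxy)benzene; 3 1-bromo-3-methylbut-2-ene (prenyl bromide)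
Product: 5 1,3-bis(methoxymethoxy)-2-(3-methylbut-2-en-1-yl)benzene, via [2,6-bis(methoxymethoxy)phenyl]lithium 4 (not isolated)
Conditions: n-BuLi, THF, 0 °C → rt; CuI (10 mol %), 3, −20 °C → rt
Reagents that add atoms: none
Why: Directed ortho-metalation occurs at the carbon flanked by both OMOM groups, and copper-assisted SN2 alkylation by the allylic bromide places the prenyl group between the two oxygens.

Step 3
Reactants: 5 1,3-bis(methoxymethoxy)-2-(3-methylbut-2-en-1-yl)benzene
Product: 6 3-(methoxymethoxy)-2-(3-methylbut-2-en-1-yl)phenol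
Conditions: p-TsOH·H2O (cat.), MeOH, 40 °C, stopped at partial conversion (5 recovered and resubmitted)
Reagents that add atoms: none
Why: Acid-catalysed transacetalisation of one of two symmetry-equivalent MOM acetals, run to partial conversion, should give the mono-phenol without any regiochemical issue because 5 is Cs-symmetric.

Step 4
Reactants: 6 3-(methoxymethoxy)-2-(3-methylbut-2-en-1-yl)phenol; 7 [(2R)-oxiran-2-yl]methyl 3-nitrobenzenesulfonate ((R)-glycidyl nosylate)
Product: 8 (2R)-2-{[3-(methoxymethoxy)-2-(3-methylbut-2-en-1-yl)phenoxy]methyl}oxirane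
Conditions: K2CO3, DMF, rt
Reagents that add atoms: none
Why: Direct SN2 displacement of the arenesulfonate at its primary carbon (Williamson etherification) does not touch the stereocentre, so the (R) configuration of 7 is carried into 8.

Step 5
Reactants: 9 cyclohexane-1,3-dione; 10 3-methylbut-2-enal
Product: 12 2,2-dimethyl-2,6,7,8-tetrahydro-5H-chromen-5-one, via 2-(3-methylbut-2-en-1-ylidene)cyclohexane-1,3-dione 11 (not isolated)
Conditions: ethylenediammonium diacetate (10 mol %), MeOH, rt → 50 °C
Reagents that add atoms: none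
Why: Knoevenagel condensation gives the 1-oxatriene 11, which closes by oxa-6π-electrocyclisation (formal [3+3] annulation), so the pyran is fused at the carbon between the two oxygen functions, a regiochemistry that direct chromenylation of resorcinol would not secure.

Step 6
Reactants: 12 2,2-dimethyl-2,6,7,8-tetrahydro-5H-chromen-5-one
Product: 14 2,2-dimethyl-2H-chromen-5-ol, via 2,2-dimethyl-6-(phenylselanyl)-2,6,7,8-tetrahydro-5H-chromen-5-one 13 (not isolated)
Conditions: LDA, THF, −78 °C; PhSeCl, −78 °C; then 30% H2O2, pyridine, CH2Cl2, 0 °C → rt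
Reagents that add atoms: none
Why: Kinetic α′-deprotonation of the vinylogous ester at C6, α-selenenylation and selenoxide syn-elimination add the missing unsaturation, and the product enolises to the aromatic phenol while cold H2O2 leaves the chromene alkene alone.

Step 7
Reactants: 14 2,2-dimethyl-2H-chromen-5-ol
Product: 15 5-(methoxymethoxy)-2,2-dimethyl-2H-chromene
Conditions: NaH, MOMCl, DMF, 0 °C → rt
Reagents that add atoms: chloromethyl methyl ether (MOMCl), COCCl
Why: Williamson-type O-alkylation protects the future O2′ and provides the directing group for the next metalation.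

Step 8
Reactants: 15 5-(methoxymethoxy)-2,2-dimethyl-2H-chromene; 8 (2R)-2-{[3-(methoxymethoxy)-2-(3-methylbut-2-en-1-yl)phenoxy]methyl}oxirane
Product: 18 (2R)-1-[5-(methoxymethoxy)-2,2-dimethyl-2H-chromen-6-yl]-3-[3-(methoxymethoxy)-2-(3-methylbut-2-en-1-yl)phenoxy]propan-2-ol, via [5-(methoxymethoxy)-2,2-dimethyl-2H-chromen-6-yl]lithium 16 (not isolated), via [5-(methoxymethoxy)-2,2-dimethyl-2H-chromen-6-yl]magnesium bromide 17 (not isolated)
Conditions: n-BuLi, THF, 0 °C; MgBr2·OEt2, −20 °C; CuI (10 mol %), 8, −30 → 0 °C; then H2O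
Reagents that add atoms: none
Why: Directed ortho-metalation can only occur at C6 because the other position ortho to OMOM is the ring-fusion carbon, and after Li→Mg exchange the copper-catalysed SN2 opening of the terminal epoxide at its CH2 carbon leaves the stereocentre untouched.

Step 9
Reactants: 18 (2R)-1-[5-(methoxymethoxy)-2,2-dimethyl-2H-chromen-6-yl]-3-[3-(methoxymethoxy)-2-(3-methylbut-2-en-1-yl)phenoxy]propan-2-ol
Product: 19 (2R)-1-[5-(methoxymethoxy)-2,2-dimethyl-2H-chromen-6-yl]-3-[3-(methoxymethoxy)-2-(3-methylbut-2-en-1-yl)phenoxy]propan-2-yl methanesulfonate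
Conditions: MsCl, Et3N, CH2Cl2, −20 → 0 °C; cold aqueous work-up, used without chromatography
Reagents that add atoms: methanesulfonyl chloride, CS(=O)(=O)Cl
Why: O-sulfonylation of the secondary alcohol breaks no bond at carbon, so the configuration is retained, and the non-ionising solvent should keep the activated ester intact.

Step 10
Reactants: 19 (2R)-1-[5-(methoxymethoxy)-2,2-dimethyl-2H-chromen-6-yl]-3-[3-(methoxymethoxy)-2-(3-methylbut-2-en-1-yl)phenoxy]propan-2-yl methanesulfonate
Product: 21 (3R)-7-(methoxymethoxy)-3-[5-(methoxymethoxy)-2,2-dimethyl-2H-chromen-6-yl]-8-(3-methylbut-2-en-1-yl)chromane, via spirocyclopropyl phenonium ion 20 (not isolated)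
Conditions: (CF3)2CHOH (0.01 M), 2,6-di-tert-butyl-4-methylpyridine, rt → 40 °C
Reagents that add atoms: none
Why: Proposed new method: in the strongly ionising, poorly nucleophilic solvent the C3–OMs bond should break with anchimeric assistance (Ar1-3 participation) from C1′ of the B ring to give the spirocyclopropyl phenonium ion 20, whose charge rests on O4′ (para) and O2′ (ortho); C4a of the A ring then opens the three-membered ring at its CH2 carbon (the future C4) and the hindered pyridine takes up the proton on rearomatisation. The closest known reaction types are the solvolytic 1,2-aryl shift of β-arylalkyl sulfonates, the capture of phenonium ions by a tethered arene to give 2-aryltetralins, and the 6-endo epoxide–arene cyclisation of aryl glycidyl ethers to chroman-3-ols, of which this is the carbocyclic counterpart; their combination on an aryloxy tether has not been shown. The dihydropyran ring closes by intramolecular Friedel–Crafts alkylation in a 6-endo-tet mode with respect to the cyclopropane (C3 and C4 both end up in the new ring), forming C4–C4a. C3 is controlled by the substrate alone: backside entry of C1′ inverts the (R)-carbinol carbon, the second substitution takes place at C4, and the result is (3R) (same descriptor because the CIP ranks change), while return of mesylate to either carbon of 20 only regenerates precursors of the same ion, so no racemisation channel opens. The step needs aryl participation to outrun participation by the O2′ acetal oxygen, hydride shift and elimination, and it needs opening at CH2 and not at CH: the para donor O4′ accelerates the Ar1-3 pathway specifically, the two-atom O1–C2 tether cannot place C4a behind the CH carbon (a strained five-ring Friedel–Crafts geometry), that carbon is also more hindered and inductively deactivated by its CH2OAr group, C4a is the most nucleophilic A-ring position (para to O7, ortho to O1), and the C8 prenyl group blocks the other ortho position.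

Step 11
Reactants: 21 (3R)-7-(methoxymethoxy)-3-[5-(methoxymethoxy)-2,2-dimethyl-2H-chromen-6-yl]-8-(3-methylbut-2-en-1-yl)chromane
Product: 22 (3R)-3-(5-hydroxy-2,2-dimethyl-2H-chromen-6-yl)-8-(3-methylbut-2-en-1-yl)chroman-7-ol (target)
Conditions: 3 M aq HCl (cat.), MeOH–THF, 40 °C
Reagents that add atoms: none
Why: Mild acid-catalysed methanolysis of the two phenolic MOM acetals is a deprotection with precedent on o-prenylphenols and 2,2-dimethylchromenes, and C3 carries no leaving group or acidic hydrogen that could scramble it.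

Compound list
1 | resorcinol | Oc1cccc(O)c1 | starting material
2 | 1,3-bis(methoxymethoxy)benzene | COCOc1cccc(OCOC)c1 | intermediate
3 | 1-bromo-3-methylbut-2-ene | CC(C)=CCBr | starting material
4 | [2,6-bis(methoxymethoxy)phenyl]lithium | [Li]c1c(OCOC)cccc1OCOC | intermediate (not isolated)
5 | 1,3-bis(methoxymethoxy)-2-(3-methylbut-2-en-1-yl)benzene | CC(C)=CCc1c(OCOC)cccc1OCOC | intermediate
6 | 3-(methoxymethoxy)-2-(3-methylbut-2-en-1-yl)phenol | CC(C)=CCc1c(O)cccc1OCOC | intermediate
7 | [(2R)-oxiran-2-yl]methyl 3-nitrobenzenesulfonate | O=S(=O)(OC[C@H]1CO1)c1cccc([N+](=O)[O-])c1 | starting material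
8 | (2R)-2-{[3-(methoxymethoxy)-2-(3-methylbut-2-en-1-yl)phenoxy]methyl}oxirane | CC(C)=CCc1c(OCOC)cccc1OC[C@H]1CO1 | intermediate
9 | cyclohexane-1,3-dione | O=C1CCCC(=O)C1 | starting material
10 | 3-methylbut-2-enal | CC(C)=CC=O | starting material
11 | 2-(3-methylbut-2-en-1-ylidene)cyclohexane-1,3-dione | CC(C)=CC=C1C(=O)CCCC1=O | intermediate (not isolated)
12 | 2,2-dimethyl-2,6,7,8-tetrahydro-5H-chromen-5-one | CC1(C)C=CC2=C(CCCC2=O)O1 | intermediate
13 | 2,2-dimethyl-6-(phenylselanyl)-2,6,7,8-tetrahydro-5H-chromen-5-one (racemic) | CC1(C)C=CC2=C(CCC([Se]c3ccccc3)C2=O)O1 | intermediate (not isolated)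
14 | 2,2-dimethyl-2H-chromen-5-ol | CC1(C)C=Cc2c(O)cccc2O1 | intermediate
15 | 5-(methoxymethoxy)-2,2-dimethyl-2H-chromene | COCOc1cccc2OC(C)(C)C=Cc12 | intermediate
16 | [5-(methoxymethoxy)-2,2-dimethyl-2H-chromen-6-yl]lithium | [Li]c1ccc2OC(C)(C)C=Cc2c1OCOC | intermediate (not isolated)
17 | [5-(methoxymethoxy)-2,2-dimethyl-2H-chromen-6-yl]magnesium bromide | Br[Mg]c1ccc2OC(C)(C)C=Cc2c1OCOC | intermediate (not isolated)
18 | (2R)-1-[5-(methoxymethoxy)-2,2-dimethyl-2H-chromen-6-yl]-3-[3-(methoxymethoxy)-2-(3-methylbut-2-en-1-yl)phenoxy]propan-2-ol | CC(C)=CCc1c(OCOC)cccc1OC[C@H](O)Cc1ccc2OC(C)(C)C=Cc2c1OCOC | intermediate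
19 | (2R)-1-[5-(methoxymethoxy)-2,2-dimethyl-2H-chromen-6-yl]-3-[3-(methoxymethoxy)-2-(3-methylbut-2-en-1-yl)phenoxy]propan-2-yl methanesulfonate | CC(C)=CCc1c(OCOC)cccc1OC[C@H](OS(C)(=O)=O)Cc1ccc2OC(C)(C)C=Cc2c1OCOC | intermediate
20 | spirocyclopropyl phenonium ion (C1′ spiro-bridging C3 and C4, charge drawn on the pyran oxygen, C3 already inverted, spiro centre unassigned) | CC(C)=CCc1c(OCOC)cccc1OC[C@@H]1CC12C=CC3=[O+]C(C)(C)C=CC3=C2OCOC | intermediate (not isolated)
21 | (3R)-7-(methoxymethoxy)-3-[5-(methoxymethoxy)-2,2-dimethyl-2H-chromen-6-yl]-8-(3-methylbut-2-en-1-yl)chromane | CC(C)=CCc1c(OCOC)ccc2c1OC[C@@H](c1ccc3c(c1OCOC)C=CC(C)(C)O3)C2 | intermediate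
22 | (3R)-3-(5-hydroxy-2,2-dimethyl-2H-chromen-6-yl)-8-(3-methylbut-2-en-1-yl)chroman-7-ol | CC(C)=CCc1c(O)ccc2c1OC[C@@H](c1ccc3c(c1O)C=CC(C)(C)O3)C2 | target

Total step count: 11
Longest linear sequence: 8 steps (steps 1–4 and 8–11)

Steps most likely to fail

Step 10. Several processes may compete with the intended course: participation of the O2′ acetal oxygen with loss of its protecting group, hydride shift or proton loss from the ionising centre, and opening of the bridged ion at its more substituted carbon. The lability of the mesylate adds to this. The fallback uses known reactions only; it sets out from 6 and 16 and comes back at 21. Phenol 6 would be O-alkylated with 2,3-dibromopropene (K2CO3, acetone) to 1-[(2-bromoprop-2-en-1-yl)oxy]-3-(methoxymethoxy)-2-(3-methylbut-2-en-1-yl)benzene F1. Aryllithium 16 would be transmetalated with ZnCl2 to [5-(methoxymethoxy)-2,2-dimethyl-2H-chromen-6-yl]zinc chloride F2. Palladium-catalysed Negishi coupling of the two would give the 2-arylallyl aryl ether F3. Its aromatic Claisen rearrangement (N,N-diethylaniline, heat) can only reach the one free ortho carbon and forms C4–C4a in the o-(2-arylallyl)phenol F4. Catalytic asymmetric hydroboration of the 1,1-disubstituted aryl alkene with pinacolborane (chiral cobalt iminopyridine–oxazoline catalyst) would give the (R)-C,O-bis(pinacolboryl) compound F5. Oxidation (NaBO3) would turn this into the (R)-hydroxypropyl phenol F6, so that C3 is set by the catalyst. Mitsunobu etherification (PPh3, DIAD) would then close O1–C2 and give 21.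

Step 8. The magnesium salts may open the electron-rich glycidyl ether with bromide, or through its own activated arene, before the aryl group is transferred. The fallback inverts the order in which the C3 unit is attached; it sets out from 17 and 6 and comes back at 18, bypassing 7 and 8. Grignard reagent 17 would open commercial (R)-epichlorohydrin (ClC[C@H]1CO1, used in excess, CuI cat.) at the epoxide CH2 to give (2R)-1-chloro-3-[5-(methoxymethoxy)-2,2-dimethyl-2H-chromen-6-yl]propan-2-ol F7. Aqueous NaOH would close this to (2R)-2-{[5-(methoxymethoxy)-2,2-dimethyl-2H-chromen-6-yl]methyl}oxirane F8. The phenoxide of 6 (K2CO3, DMF, heat) would open the epoxide at its terminal carbon under Lewis-acid-free conditions to give 18, with the stereocentre untouched throughout.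

Step 3. The two equivalent acetals may not be differentiated, so cleavage may run on to loss of both protecting groups. The fallback avoids any statistical step by building the arene from a dione that can be O-alkylated only once; it sets out from 9 and 3 and comes back at 6. C-Alkylation of 9 with 3 (aq KOH) would give 2-(3-methylbut-2-en-1-yl)cyclohexane-1,3-dione F9. MOMCl and i-Pr2NEt would convert this into the vinylogous ester 3-(methoxymethoxy)-2-(3-methylbut-2-en-1-yl)cyclohex-2-en-1-one F10. LDA and PhSeCl would give 3-(methoxymethoxy)-2-(3-methylbut-2-en-1-yl)-6-(phenylselanyl)cyclohex-2-en-1-one F11. Oxidation with H2O2, selenoxide syn-elimination and enolisation would then deliver 6.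

Further compounds
F1 | step 10 | 1-[(2-bromoprop-2-en-1-yl)oxy]-3-(methoxymethoxy)-2-(3-methylbut-2-en-1-yl)benzene | C=C(Br)COc1cccc(OCOC)c1CC=C(C)C
F2 | step 10 | [5-(methoxymethoxy)-2,2-dimethyl-2H-chromen-6-yl]zinc chloride | Cl[Zn]c1ccc2OC(C)(C)C=Cc2c1OCOC
F3 | step 10 | 5-(methoxymethoxy)-6-{3-[3-(methoxymethoxy)-2-(3-methylbut-2-en-1-yl)phenoxy]prop-1-en-2-yl}-2,2-dimethyl-2H-chromene | C=C(COc1cccc(OCOC)c1CC=C(C)C)c1ccc2OC(C)(C)C=Cc2c1OCOC
F4 | step 10 | 3-(methoxymethoxy)-6-{2-[5-(methoxymethoxy)-2,2-dimethyl-2H-chromen-6-yl]prop-2-en-1-yl}-2-(3-methylbut-2-en-1-yl)phenol | C=C(Cc1ccc(OCOC)c(CC=C(C)C)c1O)c1ccc2OC(C)(C)C=Cc2c1OCOC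
F5 | step 10 | (R)-C,O-bis(pinacolboryl) compound (primary alkyl boronate at the future C2, aryl borate at O1) | CC1(C)OB(C[C@@H](c2ccc3OC(C)(C)C=Cc3c2OCOC)Cc2ccc(OCOC)c(CC=C(C)C)c2OB2OC(C)(C)C(C)(C)O2)OC1(C)C
F6 | step 10 | 6-{(2R)-3-hydroxy-2-[5-(methoxymethoxy)-2,2-dimethyl-2H-chromen-6-yl]propyl}-3-(methoxymethoxy)-2-(3-methylbut-2-en-1-yl)phenol | OC[C@@H](c1ccc2OC(C)(C)C=Cc2c1OCOC)Cc1ccc(OCOC)c(CC=C(C)C)c1O
F7 | step 8 | (2R)-1-chloro-3-[5-(methoxymethoxy)-2,2-dimethyl-2H-chromen-6-yl]propan-2-ol | ClC[C@H](O)Cc1ccc2OC(C)(C)C=Cc2c1OCOC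
F8 | step 8 | (2R)-2-{[5-(methoxymethoxy)-2,2-dimethyl-2H-chromen-6-yl]methyl}oxirane | C3[C@H](O3)Cc1ccc2OC(C)(C)C=Cc2c1OCOC
F9 | step 3 | 2-(3-methylbut-2-en-1-yl)cyclohexane-1,3-dione | CC(C)=CCC1C(=O)CCCC1=O
F10 | step 3 | 3-(methoxymethoxy)-2-(3-methylbut-2-en-1-yl)cyclohex-2-en-1-one | CC(C)=CCC1=C(OCOC)CCCC1=O
F11 | step 3 | 3-(methoxymethoxy)-2-(3-methylbut-2-en-1-yl)-6-(phenylselanyl)cyclohex-2-en-1-one (racemic) | CC(C)=CCC1=C(OCOC)CCC([Se]c2ccccc2)C1=O
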